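At early times the side product stays within the scatter of zero while target already shows: the grey run at 0.625 d reads 12% target and 0% side product. By 3.00 d the ratio of side product to target stands at 0.261 in grey and at 0.714 in blue, higher with the richer charge. So read the side product as a consecutive step, made from target and substrate together.

| setting | ochre | grey | blue | north-west | north-east | south-west |
|---|---|---|---|---|---|---|
| substrate | 2 M | 1.3 M | 3 M | 2.0 M | 2.0 M | 2.0 M |
| remark | run made earlier | run made earlier | run made earlier | a closed flask charged with all of it at once and left for 3.0 d | a single well-mixed tank run continuously and read at steady state, 15.0 d in it on average | one stirred flow tank at steady state, fed with the mixture as stated, mean residence time 3.0 d |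
| time |  |  |  | 3.0 d |  |  |

ochre run (percent of the substrate charged)

| time / h | target / % | side product / % |
|---|---|---|
| 3.00 | 0 | 0 |
| 8.00 | 4 | 0 |
| 15.0 | 7 | 3 |
| 25.0 | 16 | 5 |
| 30.0 | 15 | 0 |
| 40.0 | 22 | 7 |

grey run (percent of the substrate charged)

| time / d | target / % | side product / % |
|---|---|---|
| 0.208 | 5 | 2 |
| 0.625 | 12 | 0 |
| 1.04 | 22 | 1 |
| 1.67 | 32 | 4 |
| 2.50 | 41 | 6 |
| 3.00 | 46 | 12 |

blue run (percent of the substrate charged)

| time / d | target / % | side product / % |
|---|---|---|
| 0.208 | 0 | 2 |
| 0.625 | 9 | 3 |
| 1.04 | 9 | 2 |
| 1.67 | 18 | 8 |
| 2.50 | 22 | 14 |
| 3.00 | 28 | 20 |

(readings scatter by 2 percentage points)

- the set-up with the highest share of target in all that became target or side product, at the outlet or at the end ("none" if the first two lie within 2 percentage points) (north-west / north-east / south-west / none)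
- share of target in all that became target or side product, at the outlet or at the end, north-west
- share of target in all that became target or side product, at the outlet or at the end, north-east
- share of target in all that became target or side product, at the outlet or at the end, south-west

- percentages count the substrate that a species holds: one side product counts as two
- the stated concentrations are those of everything mixed, before any reaction; amounts are the same in each set-up
- the earlier runs were made in a closed, stirred flask

Carry one reading: the lag constant, the side-product-to-target ratio of a closed flask divided by charged c(substrate) and time, 0.0794 L mol⁻¹ d⁻¹ from blue; grey reads 0.0669 L mol⁻¹ d⁻¹.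

Turn the time first. In north-west the ratio reaches 0.476, so the target share, the selectivity, is 67.7%.

Turn the vessel next. In a tank, target stands at its outlet level for the whole stay instead of rising from zero, so take the ratio as 2 times the lag constant times outlet c(substrate) times residence time.

Turn the residence time last. Take substrate loss as first order, 0.289 d⁻¹ from grey. Outlet c(substrate) is then 1.07 M in south-west and 0.375 M in north-east. The shares come to 66.2% in south-west and 52.8% in north-east. North-west leads south-west by 1.5 percentage points, less than the margin of 2 points, so commit to none as the best set-up.

The forecast differs: it named north-east, with 77%, 97% and 89% for north-west, north-east and south-west, holding that “Selectivity therefore improves at low substrate”.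

The best set-up is north-west, with 69.3% in north-west, 61.4% in north-east and 61.1% in south-west.

    substrate + target → side product (k = 0.00424 L mol⁻¹ h⁻¹)
    substrate → target, rate k2*[substrate]/(1 + ([substrate]/sat2)) (0.730 M, k = 0.0250 h⁻¹)

With the lag constant of 0.0794 L mol⁻¹ d⁻¹, the reckoned ratio is 0.476 for north-west and 0.510 for south-west, and the flasks give 0.443 and 0.637. North-west stands 3.0 d, less than the 3.4 d half-life of target by the reaction of substrate + target alone, the other concentrations as charged, and at its end it holds 15.8% of the substrate charged as side product.

The numbers in the tables come from a simulation for substances that don't exist; noise was put on by code.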